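**Retrosynthetic overview**

1. The strategy rests on ring C: its only unsubstituted carbon, C8, lies ortho to the C7 hydroxyl and para to the diaryl ether oxygen O5, and ring D is fused on exactly this C7–C8 edge. Ring D is therefore cut last, at the C8–C(=O) and O7–CMe2 bonds, into the ring D-free depsidone triol aldehyde and 3-methylbut-2-enoic acid; the base-labile chromanone then never meets an ether- or lactone-forming step.
2. Ring B is cut at the O10–C11 ester bond to a diaryl ether hydroxy acid, and the ether at C4a–O5 to a ring C phenol and a ring A aryl fluoride flanked by formyl and tert-butyl ester. SNAr on this doubly activated fluoride is chosen because both partners are doubly ortho-substituted, which a metal-catalysed etherification tolerates poorly.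
3. The lactone oxygen of ring C is installed before the union (Baeyer–Villiger oxidation of a formyl group) and masked as a MOM ether, so the ring A formyl group never meets a peracid. Ring C comes from 5-methylpyrogallol, ring A from 3-fluoro-5-methylphenol.
4. Ring order: rings A and C are bought as benzenes; ring B closes in step 12, ring D in step 14.

Key step: step 14

Remark: locants follow 11H-dibenzo[b,e][1,4]dioxepin-11-one numbering (ring A = formyl-bearing benzene C1–C4a/C11a, ring B = seven-membered lactone, ring C = oxygenated benzene C5a–C9a, ring D = fused 2,2-dimethyl-2,3-dihydropyran-4-one); the target is achiral; 5-methylpyrogallol and 3-fluoro-5-methylphenol are taken as commercial.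

**Ring C fragment**

Step 1
Reactants: 1 5-methylpyrogallol
Product: 2 2,3,4-trihydroxy-6-methylbenzaldehyde
Conditions: POCl3, DMF, MeCN, 0 °C → rt; then H2O, 50 °C
Reagents that add atoms: N,N-dimethylformamide CN(C)C=O; water O
Why: Vilsmeier–Haack formylation; the two free ring positions are equivalent by symmetry and activated by the hydroxyls, so hydrolysis of the iminium salt should give one aldehyde.

Step 2
Reactants: 2 2,3,4-trihydroxy-6-methylbenzaldehyde
Product: 3 3,4-bis(benzyloxy)-2-hydroxy-6-methylbenzaldehyde
Conditions: BnBr (2.1 equiv), K2CO3 (2.2 equiv), DMF, 0 °C → rt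
Reagents that add atoms: benzyl bromide BrCc1ccccc1
Why: Williamson etherification; the 2-hydroxyl is held in a hydrogen bond to the formyl group and should be spared while the 3- and 4-hydroxyls are benzylated.

Step 3
Reactants: 3 3,4-bis(benzyloxy)-2-hydroxy-6-methylbenzaldehyde
Product: 4 2-(allyloxy)-3,4-bis(benzyloxy)-6-methylbenzaldehyde
Conditions: allyl bromide, K2CO3, DMF, 60 °C
Reagents that add atoms: allyl bromide C=CCBr
Why: Williamson etherification of the remaining chelated phenol under forcing conditions, giving a temporary group that is orthogonal to benzyl and MOM ethers.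

Step 4
Reactants: 4 2-(allyloxy)-3,4-bis(benzyloxy)-6-methylbenzaldehyde
Product: 6 2-(allyloxy)-3,4-bis(benzyloxy)-6-methylphenol, via aryl formate 5 (not isolated)
Conditions: mCPBA (1.2 equiv), CH2Cl2, 0 °C → rt; then K2CO3 (cat.), MeOH, rt
Reagents that add atoms: meta-chloroperoxybenzoic acid OOC(=O)c1cccc(Cl)c1
Why: Baeyer–Villiger (Dakin-type) oxidation; the aryl group, made electron-rich by the para benzyloxy and ortho allyloxy groups, migrates to give the formate, which is methanolysed, while the monosubstituted allyl alkene is epoxidised far more slowly.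

Step 5
Reactants: 6 2-(allyloxy)-3,4-bis(benzyloxy)-6-methylphenol
Product: 7 3-(allyloxy)-1,2-bis(benzyloxy)-4-(methoxymethoxy)-5-methylbenzene
Conditions: MOMCl, iPr2NEt, CH2Cl2, 0 °C → rt
Reagents that add atoms: chloromethyl methyl ether COCCl
Why: O-alkylation to the MOM acetal, which marks the future lactone oxygen and is later removed by the same acid that cleaves the tert-butyl ester.

Step 6
Reactants: 7 3-(allyloxy)-1,2-bis(benzyloxy)-4-(methoxymethoxy)-5-methylbenzene
Product: 8 2,3-bis(benzyloxy)-6-(methoxymethoxy)-5-methylphenol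
Conditions: Pd(PPh3)4 (cat.), morpholine, THF, rt
Reagents that add atoms: none
Why: Tsuji–Trost deallylation; the π-allylpalladium intermediate is captured by morpholine and only the allyl ether is cleaved, freeing the hydroxyl that becomes the diaryl ether oxygen.

**Ring A fragment**

Step 7
Reactants: 9 3-fluoro-5-methylphenol
Product: 10 1-(benzyloxy)-3-fluoro-5-methylbenzene
Conditions: BnBr, K2CO3, DMF, rt
Reagents that add atoms: benzyl bromide BrCc1ccccc1
Why: Williamson etherification of an unhindered phenol.

Step 8
Reactants: 10 1-(benzyloxy)-3-fluoro-5-methylbenzene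
Product: 12 2-(benzyloxy)-6-fluoro-4-methylbenzaldehyde, via aryllithium 11 (not isolated)
Conditions: n-BuLi, THF, −78 °C; DMF, −78 °C → 0 °C; aq. NH4Cl
Reagents that add atoms: N,N-dimethylformamide CN(C)C=O
Why: Directed ortho-metalation; the C–H between fluorine and the benzyloxy oxygen is acidified by both groups and should be removed much faster than the benzylic hydrogens at −78 °C, and the aryllithium is formylated by DMF.

Step 9
Reactants: 12 2-(benzyloxy)-6-fluoro-4-methylbenzaldehyde
Product: 13 6-(benzyloxy)-3-bromo-2-fluoro-4-methylbenzaldehyde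
Conditions: NBS, DMF, rt
Reagents that add atoms: N-bromosuccinimide O=C1CCC(=O)N1Br
Why: Electrophilic aromatic bromination; C5 of 12 is para to the benzyloxy group and flanked by methyl and the small fluorine, whereas C3 is ortho to it and more hindered, so bromine should enter at C5.

Step 10
Reactants: 13 6-(benzyloxy)-3-bromo-2-fluoro-4-methylbenzaldehyde
Product: 16 tert-butyl 4-(benzyloxy)-2-fluoro-3-formyl-6-methylbenzoate, via lithium hemiaminal alkoxide 14 (not isolated), via dilithio species 15 (not isolated)
Conditions: lithium morpholide (morpholine, n-BuLi), THF, −78 °C; n-BuLi, −78 °C; Boc2O, −78 → −40 °C; aq. NH4Cl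
Reagents that add atoms: di-tert-butyl dicarbonate CC(C)(C)OC(=O)OC(=O)OC(C)(C)C
Why: In-situ protection of the aldehyde as its lithium α-amino alkoxide, bromine–lithium exchange and acylation of the aryllithium by Boc2O; the ortho-fluoroaryllithium is kept at −78 °C to prevent loss of LiF, and aqueous work-up returns the formyl group.

**Union and end game**

Step 11
Reactants: 8 2,3-bis(benzyloxy)-6-(methoxymethoxy)-5-methylphenol; 16 tert-butyl 4-(benzyloxy)-2-fluoro-3-formyl-6-methylbenzoate
Product: 17 tert-butyl 4-(benzyloxy)-2-[2,3-bis(benzyloxy)-6-(methoxymethoxy)-5-methylphenoxy]-3-formyl-6-methylbenzoate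
Conditions: K2CO3, DMF, rt → 50 °C
Reagents that add atoms: none
Why: Nucleophilic aromatic substitution; the fluoride is activated by the ortho formyl and ortho ester groups, which stabilise the Meisenheimer intermediate, so the hindered phenoxide should couple under mild conditions.

Step 12
Reactants: 17 tert-butyl 4-(benzyloxy)-2-[2,3-bis(benzyloxy)-6-(methoxymethoxy)-5-methylphenoxy]-3-formyl-6-methylbenzoate
Product: 19 3,6,7-tris(benzyloxy)-1,9-dimethyl-11-oxo-11H-dibenzo[b,e][1,4]dioxepine-4-carbaldehyde, via seco hydroxy acid 18 (not isolated)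
Conditions: TFA/CH2Cl2/H2O (10:10:1), anisole, 0 °C → rt; evaporate from toluene; TFAA, toluene, rt
Reagents that add atoms: none
Why: Acidolysis removes the tert-butyl ester and the MOM acetal while the benzyl ethers stay, and the mixed trifluoroacetic anhydride (acylium ion) of the doubly ortho-substituted acid is trapped by the neighbouring ring C hydroxyl in a 7-exo-trig lactonisation (mixed-anhydride esterification of hindered acids with phenols); no phenoxide is formed, so no Smiles shift of the activated ether can occur, and both carbons ortho to the ether oxygen on ring C are substituted, so no xanthone can form.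

Step 13
Reactants: 19 3,6,7-tris(benzyloxy)-1,9-dimethyl-11-oxo-11H-dibenzo[b,e][1,4]dioxepine-4-carbaldehyde
Product: 20 3,6,7-trihydroxy-1,9-dimethyl-11-oxo-11H-dibenzo[b,e][1,4]dioxepine-4-carbaldehyde
Conditions: H2 (1 atm), 10% Pd/C, EtOAc, rt; work-up under argon
Reagents that add atoms: none
Why: Catalytic hydrogenolysis of the three benzyl aryl ethers; the hindered formyl group, hydrogen-bonded to the freed ortho hydroxyl, should be reduced much more slowly, so the reaction is stopped after three equivalents of hydrogen.

Step 14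
Reactants: 20 3,6,7-trihydroxy-1,9-dimethyl-11-oxo-11H-dibenzo[b,e][1,4]dioxepine-4-carbaldehyde; 21 3-methylbut-2-enoic acid
Product: 23 CNP0271978.0, via hydroxyaryl enone 22 (not isolated)
Conditions: 21 (1.2 equiv), P2O5/CH3SO3H (1:10 w/w), 65 °C; ice-water
Reagents that add atoms: none
Why: In P2O5/CH3SO3H the acid 21 forms a mixed anhydride or acylium ion that acylates C8 of ring C, directly or through an aryl ester and Fries migration, to give the 2-hydroxyaryl enone 22. The closest known reaction type is the one-pot conversion of phenols and 3-methylbut-2-enoic acid into 2,2-dimethylchroman-4-ones in this medium, established for pyrogallol- and resorcinol-type phenols. Ring D then closes by acid-promoted 6-endo-trig oxa-Michael addition of the C7 hydroxyl to the dimethyl-substituted β-carbon; no stereocentre arises because that carbon carries two methyl groups. The step needs reaction on ring C and not ring A, C-acylation at C8 and closure through O7. These follow because ring A is deactivated by its formyl and lactone carbonyl groups, C8 is the only free carbon of ring C and is activated by the ortho C7 hydroxyl and the para ether oxygen O5, and O7 is the only hydroxyl ortho to C8. Only a slight excess of 21 and a moderate temperature are used, to limit acylation of the chelated ring A phenol and attack of ring C on the protonated formyl group.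

**Compound list**

1 | 5-methylpyrogallol (5-methylbenzene-1,2,3-triol) | Cc1cc(O)c(O)c(O)c1 | starting material
2 | 2,3,4-trihydroxy-6-methylbenzaldehyde | O=Cc1c(C)cc(O)c(O)c1O | intermediate
3 | 3,4-bis(benzyloxy)-2-hydroxy-6-methylbenzaldehyde | O=Cc1c(C)cc(OCc2ccccc2)c(OCc2ccccc2)c1O | intermediate
4 | 2-(allyloxy)-3,4-bis(benzyloxy)-6-methylbenzaldehyde | O=Cc1c(C)cc(OCc2ccccc2)c(OCc2ccccc2)c1OCC=C | intermediate
5 | 2-(allyloxy)-3,4-bis(benzyloxy)-6-methylphenyl formate | O=COc1c(C)cc(OCc2ccccc2)c(OCc2ccccc2)c1OCC=C | intermediate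
6 | 2-(allyloxy)-3,4-bis(benzyloxy)-6-methylphenol | Oc1c(C)cc(OCc2ccccc2)c(OCc2ccccc2)c1OCC=C | intermediate
7 | 3-(allyloxy)-1,2-bis(benzyloxy)-4-(methoxymethoxy)-5-methylbenzene | COCOc1c(C)cc(OCc2ccccc2)c(OCc2ccccc2)c1OCC=C | intermediate
8 | 2,3-bis(benzyloxy)-6-(methoxymethoxy)-5-methylphenol | COCOc1c(C)cc(OCc2ccccc2)c(OCc2ccccc2)c1O | intermediate
9 | 3-fluoro-5-methylphenol | Cc1cc(O)cc(F)c1 | starting material
10 | 1-(benzyloxy)-3-fluoro-5-methylbenzene | Cc1cc(F)cc(OCc2ccccc2)c1 | intermediate
11 | [2-(benzyloxy)-6-fluoro-4-methylphenyl]lithium | [Li]c1c(F)cc(C)cc1OCc1ccccc1 | intermediate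
12 | 2-(benzyloxy)-6-fluoro-4-methylbenzaldehyde | O=Cc1c(F)cc(C)cc1OCc1ccccc1 | intermediate
13 | 6-(benzyloxy)-3-bromo-2-fluoro-4-methylbenzaldehyde | O=Cc1c(F)c(Br)c(C)cc1OCc1ccccc1 | intermediate
14 | lithium [6-(benzyloxy)-3-bromo-2-fluoro-4-methylphenyl](morpholin-4-yl)methanolate | [Li]OC(N1CCOCC1)c1c(F)c(Br)c(C)cc1OCc1ccccc1 | intermediate
15 | lithium [6-(benzyloxy)-2-fluoro-3-lithio-4-methylphenyl](morpholin-4-yl)methanolate | [Li]OC(N1CCOCC1)c1c(F)c([Li])c(C)cc1OCc1ccccc1 | intermediate
16 | tert-butyl 4-(benzyloxy)-2-fluoro-3-formyl-6-methylbenzoate | O=Cc1c(F)c(C(=O)OC(C)(C)C)c(C)cc1OCc1ccccc1 | intermediate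
17 | tert-butyl 4-(benzyloxy)-2-[2,3-bis(benzyloxy)-6-(methoxymethoxy)-5-methylphenoxy]-3-formyl-6-methylbenzoate | O=Cc1c(Oc2c(OCc3ccccc3)c(OCc3ccccc3)cc(C)c2OCOC)c(C(=O)OC(C)(C)C)c(C)cc1OCc1ccccc1 | intermediate
18 | 4-(benzyloxy)-2-[2,3-bis(benzyloxy)-6-hydroxy-5-methylphenoxy]-3-formyl-6-methylbenzoic acid | O=Cc1c(Oc2c(OCc3ccccc3)c(OCc3ccccc3)cc(C)c2O)c(C(=O)O)c(C)cc1OCc1ccccc1 | intermediate
19 | 3,6,7-tris(benzyloxy)-1,9-dimethyl-11-oxo-11H-dibenzo[b,e][1,4]dioxepine-4-carbaldehyde | Cc1cc(OCc2ccccc2)c(C=O)c2c1C(=O)Oc1c(C)cc(OCc3ccccc3)c(OCc3ccccc3)c1O2 | intermediate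
20 | 3,6,7-trihydroxy-1,9-dimethyl-11-oxo-11H-dibenzo[b,e][1,4]dioxepine-4-carbaldehyde (ring D-free depsidone triol aldehyde) | Cc1cc(O)c(C=O)c2c1C(=O)Oc1c(C)cc(O)c(O)c1O2 | intermediate
21 | 3-methylbut-2-enoic acid | CC(C)=CC(=O)O | starting material
22 | 3,6,7-trihydroxy-1,9-dimethyl-8-(3-methylbut-2-enoyl)-11-oxo-11H-dibenzo[b,e][1,4]dioxepine-4-carbaldehyde | Cc1cc(O)c(C=O)c2c1C(=O)Oc1c(C)c(C(=O)C=C(C)C)c(O)c(O)c1O2 | intermediate
23 | CNP0271978.0: depsidone 20 carrying a 2,2-dimethyl-2,3-dihydropyran-4-one ring fused at C7–C8 (ring oxygen on C7, ketone carbon on C8) | Cc1cc(O)c(C=O)c2c1C(=O)Oc1c(C)c3c(c(O)c1O2)OC(C)(C)CC3=O | target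

**Step count and risks**

Total steps: 14. Longest linear sequence: 10 (steps 1–6, then 11–14).

Steps most likely to fail:

1. Step 14 (key step). In the superacid the unprotected substrate may be diverted by acylation at oxygen (including the ring A phenol) without migration to carbon, by attack of ring C of one molecule on the protonated formyl group of another, or by acid opening of the lactone. The fallback sets out from 20 and separates O-acylation from C–C bond formation. Treatment of 20 with 3-methylbut-2-enoyl chloride (1.05 equiv), pyridine, CH2Cl2, −20 °C should acylate the ring C catechol and leave the chelated ring A phenol, giving 4-formyl-3,6-dihydroxy-1,9-dimethyl-11-oxo-11H-dibenzo[b,e][1,4]dioxepin-7-yl 3-methylbut-2-enoate F1 (its 6-O isomer, related by acyl shift, serves equally). Fries rearrangement with AlCl3 in nitrobenzene (rt → 50 °C) moves the acyl group to C8, the only free carbon, and the ortho-hydroxy enone closes to the chromanone on acidic work-up, coming back to the route at 23.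

2. Step 10. The formyl group may be masked incompletely, so that butyllithium adds to it, or lithium morpholide may attack the activated C–F bond instead of the carbonyl. The fallback sets out from 13 and uses an isolated acetal. Ethylene glycol, TsOH, toluene, Dean–Stark gives 2-[6-(benzyloxy)-3-bromo-2-fluoro-4-methylphenyl]-1,3-dioxolane F2. Bromine–lithium exchange (n-BuLi, THF, −78 °C) and quenching with Boc2O gives tert-butyl 4-(benzyloxy)-3-(1,3-dioxolan-2-yl)-2-fluoro-6-methylbenzoate F3. Mild hydrolysis (aqueous oxalic acid, THF, rt) removes the dioxolane without touching the tert-butyl ester and comes back to the route at 16.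

3. Step 2. Site selectivity may be lost, through over-alkylation to the tribenzyl ether or alkylation of the 2-hydroxyl in place of the 3-hydroxyl. The fallback sets out from 2 and replaces selective protection by selective deprotection. Exhaustive benzylation (BnBr in excess, K2CO3, DMF, 60 °C) gives 2,3,4-tris(benzyloxy)-6-methylbenzaldehyde F4. MgBr2·OEt2 (toluene/Et2O, reflux) then cleaves only the benzyl ether ortho to the formyl group through a six-membered magnesium chelate, coming back to the route at 3.

**Further compounds**

F1 | step 14 | 4-formyl-3,6-dihydroxy-1,9-dimethyl-11-oxo-11H-dibenzo[b,e][1,4]dioxepin-7-yl 3-methylbut-2-enoate | Cc1cc(O)c(C=O)c2c1C(=O)Oc1c(C)cc(OC(=O)C=C(C)C)c(O)c1O2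
F2 | step 10 | 2-[6-(benzyloxy)-3-bromo-2-fluoro-4-methylphenyl]-1,3-dioxolane | Cc1cc(OCc2ccccc2)c(C2OCCO2)c(F)c1Br
F3 | step 10 | tert-butyl 4-(benzyloxy)-3-(1,3-dioxolan-2-yl)-2-fluoro-6-methylbenzoate | Cc1cc(OCc2ccccc2)c(C2OCCO2)c(F)c1C(=O)OC(C)(C)C
F4 | step 2 | 2,3,4-tris(benzyloxy)-6-methylbenzaldehyde | O=Cc1c(C)cc(OCc2ccccc2)c(OCc2ccccc2)c1OCc1ccccc1
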